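**Retrosynthetic overview**
1. Feature: ring C (C3a', C4', C5', C6', C7', C7a') carries oxygen on C7a' and C6' and carbon on the adjacent C3a' (to C3') and C4' (to C3). This is the pattern of a 6-substituted 2,4-dihydroxybenzoate (orsellinate type), so ring C can be folded from a linear poly-β-carbonyl chain.
2. Late cuts: five O-benzyl groups and C5–CHO (from C5–Br). Ring D is opened at C3'–C2' and C2'–O1' to an ortho-quinone methide of ring C plus a chiral 4-(benzyloxy)benzyl sulfur ylide, and C3' is the former ester carbon.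
3. Key cut: C3a'–C4' of ring C, leading back to a methyl 3,5,7-trioxoheptanoate masked as a diketo-dioxinone. Its terminal ketone carbon (future C4') already holds C3.
4. The diketo-dioxinone is cut next to that ketone into the trans ring A/B 3-carboxylic acid and a keto-dioxinone dianion. Ring B comes from a rhodium carbene C–H insertion (C2–C3), followed by epimerisation at C3.
5. Ring order: B (step 4), C (step 8), D (step 15); rings A, E, G and G' are bought. C5 travels as bromide and all phenols as benzyl ethers, so no aldehyde or acetal meets the acids or the ylide, and no strong Lewis acid is needed that could ionise C2–O1 or C2'–O1'.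

Key step: step 8

Assumption: Rh2(S-PTTL)4 is taken to give the 2R series; the catalyst exists as either enantiomer, so the mirror-image reagent would be used if the sense of induction proved opposite. The sulfide also exists as either enantiomer, and its hand is chosen to deliver the 2'R,3'R series.

Step 1
Reactants: 1 methyl 2-(2-hydroxyphenyl)acetate
Product: 2 methyl 2-(5-bromo-2-hydroxyphenyl)acetate
Conditions: NBS (1.0 equiv), MeCN, 0 °C to rt
Reagents that add atoms: N-bromosuccinimide, O=C1CCC(=O)N1Br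
Why: Electrophilic aromatic bromination of a phenol with NBS in MeCN should go to the open position para to the hydroxyl, which is the future C5.

Step 2
Reactants: 2 methyl 2-(5-bromo-2-hydroxyphenyl)acetate; 3 4-(benzyloxy)benzyl chloride
Product: 4 methyl 2-[2-{[4-(benzyloxy)phenyl]methoxy}-5-bromophenyl]acetate
Conditions: K2CO3, cat. KI, DMF, 50 °C
Reagents that add atoms: none
Why: Williamson ether synthesis of a phenoxide with a reactive benzylic chloride installs O1, C2 and ring G.

Step 3
Reactants: 4 methyl 2-[2-{[4-(benzyloxy)phenyl]methoxy}-5-bromophenyl]acetate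
Product: 5 methyl 2-[2-{[4-(benzyloxy)phenyl]methoxy}-5-bromophenyl]-2-diazoacetate
Conditions: 4-acetamidobenzenesulfonyl azide, DBU, MeCN, 0 °C to rt
Reagents that add atoms: 4-acetamidobenzenesulfonyl azide, CC(=O)Nc1ccc(cc1)S(=O)(=O)N=[N+]=[N-]
Why: Regitz diazo transfer works on arylacetates because DBU is strong enough to form the benzylic ester enolate.

Step 4
Reactants: 5 methyl 2-[2-{[4-(benzyloxy)phenyl]methoxy}-5-bromophenyl]-2-diazoacetate
Product: 6 methyl (2R,3S)-2-[4-(benzyloxy)phenyl]-5-bromo-2,3-dihydrobenzofuran-3-carboxylate (cis)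
Conditions: Rh2(S-PTTL)4 (dirhodium tetrakis[N-phthaloyl-(S)-tert-leucinate], 1 mol %), toluene, −60 °C
Reagents that add atoms: none
Why: Loss of N2 gives a donor/acceptor rhodium carbene that undergoes intramolecular 1,5 C–H insertion into the electron-rich ArO–CH2–Ar methylene (C2–C3 bond, ring B); the chiral carboxylate pocket selects one enantiotopic hydrogen and sets C2 as R, and the concerted insertion gives the kinetic cis (3S) ester.

Step 5
Reactants: 6 methyl (2R,3S)-2-[4-(benzyloxy)phenyl]-5-bromo-2,3-dihydrobenzofuran-3-carboxylate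
Product: 8 (2R,3R)-2-[4-(benzyloxy)phenyl]-5-bromo-2,3-dihydrobenzofuran-3-carboxylic acid (trans), via trans methyl ester 7 (not isolated)
Conditions: NaOMe (0.3 equiv), MeOH–THF, rt; then LiOH, H2O, rt; then 1 M HCl to pH 3
Reagents that add atoms: lithium hydroxide, [Li+].[OH-]
Why: Base epimerisation through the ester enolate sets C3 as R in the thermodynamically preferred trans relation to the untouched C2 (loss of O1 from the enolate would be the reverse of a 5-endo-trig closure and has poor overlap), and saponification then gives the acid.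

Step 6
Reactants: 9 2,2,6-trimethyl-4H-1,3-dioxin-4-one; 10 acetyl chloride
Product: 11 2,2-dimethyl-6-(2-oxopropyl)-4H-1,3-dioxin-4-one
Conditions: 9 (2 equiv), LiN(SiMe3)2 (2 equiv), THF, −78 °C; 10 (1 equiv), −78 to −20 °C; then 1 M HCl
Reagents that add atoms: none
Why: The lithium dienolate of the dioxinone is C-acylated at its γ-carbon (vinylogous Claisen-type acylation), and the excess enolate takes up the more acidic proton of the product.

Step 7
Reactants: 8 (2R,3R)-2-[4-(benzyloxy)phenyl]-5-bromo-2,3-dihydrobenzofuran-3-carboxylic acid; 11 2,2-dimethyl-6-(2-oxopropyl)-4H-1,3-dioxin-4-one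
Product: 14 6-{4-[(2R,3R)-2-(4-benzyloxyphenyl)-5-bromo-2,3-dihydrobenzofuran-3-yl]-2,4-dioxobutyl}-2,2-dimethyl-4H-1,3-dioxin-4-one (diketo-dioxinone), via acyl imidazole 12 (not isolated), via dilithio dianion 13 (not isolated)
Conditions: 8, 1,1'-carbonyldiimidazole, THF, rt, then argon purge; separately 11 (3 equiv), LiN(iPr)2 (6 equiv), THF, −78 to −40 °C; add 12 at −78 °C, warm to −20 °C; then 1 M HCl to pH 4
Reagents that add atoms: none
Why: The terminal carbanion of the 1,3-dicarbonyl dianion is its most nucleophilic site and attacks the acyl imidazole (Claisen-type C-acylation); any enolisation at C3, or passage through the derived ketene, is harmless because reprotonation returns the trans isomer dictated by the inert C2.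

Step 8
Reactants: 14 diketo-dioxinone
Product: 17 methyl 2-[(2R,3R)-2-(4-benzyloxyphenyl)-5-bromo-2,3-dihydrobenzofuran-3-yl]-4,6-dihydroxybenzoate (resorcylate; ring C formed), via acylketene 15 (not isolated), via 3,5,7-triketo ester 16 (not isolated)
Conditions: MeOH (10 equiv), PhMe, 110 °C (sealed tube); cool, Cs2CO3, MeOH, rt; then HCl/MeOH to pH 2–3, rt
Reagents that add atoms: methanol, CO
Why: Heating drives a retro-[4+2] loss of acetone from the dioxinone of 14, and the excess methanol captures acylketene 15 faster than its own enol oxygens can, giving the open triketo ester 16. Cs2CO3 then equilibrates the enolates, the ester-flanked C2 carbon (future C3a') adds to the C7 ketone (future C4', already bonded to C3), and acid completes loss of water and tautomerisation to aromatic ring C. The closest known reaction type is the biomimetic ketene trapping and aldol aromatisation of diketo-dioxinones to 6-substituted 2,4-dihydroxybenzoates. Ring C closes in the 6-(enolendo)-exo-trig mode. No stereocentre is created; C3 is enolisable in 14 to 16 but can only settle in the favoured trans relation to the base-inert C2, and after aromatisation it is no longer acidic. The step needs aldol folding (C2 to C7) rather than Claisen folding (C6 to C1) or pyranone formation, and this is secured by the greater electrophilicity of the ketone over the methyl ester, the mild carbonate base and the irreversible aromatisation.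

Step 9
Reactants: 17 resorcylate
Product: 18 methyl 4-(benzyloxy)-2-[(2R,3R)-2-(4-benzyloxyphenyl)-5-bromo-2,3-dihydrobenzofuran-3-yl]-6-hydroxybenzoate
Conditions: BnBr (1.05 equiv), K2CO3, acetone, rt to 40 °C
Reagents that add atoms: benzyl bromide, BrCc1ccccc1
Why: In this Williamson alkylation the C6' hydroxyl is the more acidic and accessible one, while the C7a' hydroxyl is held in a hydrogen bond to the ester carbonyl and stays free.

Step 10
Reactants: 18 methyl 4-(benzyloxy)-6-hydroxybenzoate derivative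
Product: 19 5-(benzyloxy)-3-[(2R,3R)-2-(4-benzyloxyphenyl)-5-bromo-2,3-dihydrobenzofuran-3-yl]-2-(hydroxymethyl)phenol
Conditions: LiAlH4, THF, 0 °C to rt; then H2O, aq NaOH
Reagents that add atoms: none
Why: Hydride reduction of the salicylate ester is assisted by the neighbouring phenoxide-bound aluminate, and the low temperature spares the aryl bromide and avoids over-reduction through a quinone methide.

Step 11
Reactants: 19 salicyl alcohol
Product: 20 4-(benzyloxy)-2-[(2R,3R)-2-(4-benzyloxyphenyl)-5-bromo-2,3-dihydrobenzofuran-3-yl]-6-hydroxybenzaldehyde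
Conditions: activated MnO2 (excess), CH2Cl2, rt
Reagents that add atoms: none
Why: MnO2 oxidises benzylic alcohols selectively, and the hydrogen-bonded salicylaldehyde that forms resists further oxidation.

Step 12
Reactants: 20 salicylaldehyde; 21 1,3-bis(benzyloxy)-5-bromobenzene
Product: 23 5-(benzyloxy)-2-{[3,5-bis(benzyloxy)phenyl](hydroxy)methyl}-3-[(2R,3R)-2-(4-benzyloxyphenyl)-5-bromo-2,3-dihydrobenzofuran-3-yl]phenol (both epimers at the carbinol carbon C3'), via arylmagnesium bromide 22 (not isolated)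
Conditions: 21 (2.5 equiv), Mg turnings, THF, 50 °C; add to 20, THF, 0 °C to rt; then H2O
Reagents that add atoms: none
Why: In this Grignard addition the first equivalent deprotonates the phenol and the second adds to the magnesium-chelated aldehyde, bringing in ring E; the configuration of the carbinol carbon does not matter because it is erased in step 15.

Step 13
Reactants: 23 ortho-hydroxybenzhydrol
Product: 24 5-(benzyloxy)-2-{[3,5-bis(benzyloxy)phenyl](4-methylphenylsulfonyl)methyl}-3-[(2R,3R)-2-(4-benzyloxyphenyl)-5-bromo-2,3-dihydrobenzofuran-3-yl]phenol (both epimers at C3')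
Conditions: p-TolSO2H (1.5 equiv), MgSO4, CH2Cl2, 0 °C to rt
Reagents that add atoms: p-toluenesulfinic acid, Cc1ccc(cc1)S(=O)O
Why: The sulfinic acid is acidic enough to ionise the carbinol to a benzhydryl cation stabilised by the ortho and para oxygens of ring C, and sulfur of the sulfinate captures it to give the stable sulfone (SN1-type substitution); no activated arene position lies within reach for a competing Friedel–Crafts closure.

Step 14
Reactants: 25 4,7,7-trimethyl-6-thiabicyclo[3.2.1]octane (isothiocineole); 3 4-(benzyloxy)benzyl chloride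
Product: 26 6-[4-(benzyloxy)benzyl]-4,7,7-trimethyl-6-thiabicyclo[3.2.1]octan-6-ium trifluoromethanesulfonate
Conditions: LiOSO2CF3, CH2Cl2–H2O, rt
Reagents that add atoms: lithium trifluoromethanesulfonate, [Li+].[O-]S(=O)(=O)C(F)(F)F
Why: S-alkylation by the reactive benzylic chloride is made irreversible by exchange of chloride for the non-nucleophilic triflate, and the less hindered sulfur lone pair should react to give one sulfonium diastereomer (configuration at sulfur not drawn).

Step 15
Reactants: 24 sulfone; 26 sulfonium triflate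
Product: 29 (2R,3R)-6-(benzyloxy)-2-[4-(benzyloxy)phenyl]-4-[(2R,3R)-2-(4-benzyloxyphenyl)-5-bromo-2,3-dihydrobenzofuran-3-yl]-3-[3,5-bis(benzyloxy)phenyl]-2,3-dihydrobenzofuran (ring D closed; 2R,3R,2'R,3'R), via ortho-quinone methide 27 (not isolated), via sulfonium benzylide 28 (not isolated)
Conditions: 26 (1.5 equiv, the enantiomer that delivers 29), Cs2CO3 (4 equiv), MeCN–CH2Cl2, −20 °C to rt
Reagents that add atoms: none
Why: Proposed new method: Cs2CO3 removes the phenol proton of 24 and p-toluenesulfinate leaves (E1cB) to give ortho-quinone methide 27, while the same base converts 26 into benzylide 28; the ylide carbon adds to C3' with rearomatisation of ring C, and phenoxide O1' then displaces the sulfide at C2' with inversion (5-exo-tet), so C3'–C2' and C2'–O1' form in one flask. The anti betaine leads to the trans ring D, and the absolute sense should follow from the single open face of the conformationally locked bicyclic ylide, which in the chosen enantiomer fixes C2' as R and, through the trans preference, C3' as R. The closest known reaction types are the [4+1] annulation of sulfone-derived ortho-quinone methides with carbonyl-stabilised sulfur ylides or chiral ammonium ylides, and the epoxidation and aziridination by this same class of chiral benzylides; pairing a chiral aryl-substituted sulfur ylide with an ortho-quinone methide is the new element.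

Step 16
Reactants: 29 pentabenzyl bromide
Product: 31 (2R,3R)-3-{(2R,3R)-6-(benzyloxy)-2-[4-(benzyloxy)phenyl]-3-[3,5-bis(benzyloxy)phenyl]-2,3-dihydrobenzofuran-4-yl}-2-[4-(benzyloxy)phenyl]-2,3-dihydrobenzofuran-5-carbaldehyde, via aryllithium 30 (not isolated)
Conditions: n-BuLi (1.1 equiv), THF, −78 °C; DMF, −78 to 0 °C; then H2O
Reagents that add atoms: N,N-dimethylformamide, CN(C)C=O
Why: Bromine–lithium exchange at −78 °C is faster than any deprotonation of benzylic C–H bonds, and trapping with DMF (Bouveault aldehyde synthesis) places the formyl group on C5.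

Step 17
Reactants: 31 pentabenzyl aldehyde
Product: 32 (2R,3R)-3-[(2R,3R)-3-(3,5-dihydroxyphenyl)-6-hydroxy-2-(4-hydroxyphenyl)-2,3-dihydrobenzofuran-4-yl]-2-(4-hydroxyphenyl)-2,3-dihydrobenzofuran-5-carbaldehyde (target)
Conditions: H2 (1 atm), 10% Pd/C, EtOAc–THF, rt, stopped after uptake of five equivalents
Reagents that add atoms: none
Why: Catalytic hydrogenolysis cleaves primary phenolic benzyl ethers much faster than it reduces a para-alkoxybenzaldehyde (a vinylogous ester) or opens the hindered secondary C2–O1 and C2'–O1' bonds, and the neutral medium leaves all four stereocentres untouched.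

**Compound list**
1 | methyl 2-(2-hydroxyphenyl)acetate | COC(=O)Cc1ccccc1O | starting material
2 | methyl 2-(5-bromo-2-hydroxyphenyl)acetate | COC(=O)Cc1cc(Br)ccc1O | intermediate
3 | 4-(benzyloxy)benzyl chloride | ClCc1ccc(OCc2ccccc2)cc1 | starting material
4 | methyl 2-[2-{[4-(benzyloxy)phenyl]methoxy}-5-bromophenyl]acetate | COC(=O)Cc1cc(Br)ccc1OCc1ccc(OCc2ccccc2)cc1 | intermediate
5 | methyl 2-[2-{[4-(benzyloxy)phenyl]methoxy}-5-bromophenyl]-2-diazoacetate | COC(=O)C(=[N+]=[N-])c1cc(Br)ccc1OCc1ccc(OCc2ccccc2)cc1 | intermediate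
6 | methyl (2R,3S)-2-[4-(benzyloxy)phenyl]-5-bromo-2,3-dihydrobenzofuran-3-carboxylate (cis) | Brc1ccc2c(c1)[C@H](C(=O)OC)[C@H](c1ccc(OCc3ccccc3)cc1)O2 | intermediate
7 | methyl (2R,3R)-2-[4-(benzyloxy)phenyl]-5-bromo-2,3-dihydrobenzofuran-3-carboxylate (trans) | Brc1ccc2c(c1)[C@@H](C(=O)OC)[C@H](c1ccc(OCc3ccccc3)cc1)O2 | intermediate
8 | (2R,3R)-2-[4-(benzyloxy)phenyl]-5-bromo-2,3-dihydrobenzofuran-3-carboxylic acid | Brc1ccc2c(c1)[C@@H](C(=O)O)[C@H](c1ccc(OCc3ccccc3)cc1)O2 | intermediate
9 | 2,2,6-trimethyl-4H-1,3-dioxin-4-one | CC1=CC(=O)OC(C)(C)O1 | starting material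
10 | acetyl chloride | CC(=O)Cl | starting material
11 | 2,2-dimethyl-6-(2-oxopropyl)-4H-1,3-dioxin-4-one | CC(=O)CC1=CC(=O)OC(C)(C)O1 | intermediate
12 | acyl imidazole of acid 8 | Brc1ccc2c(c1)[C@@H](C(=O)n1ccnc1)[C@H](c1ccc(OCc3ccccc3)cc1)O2 | intermediate
13 | dilithio dianion of 11 | [Li+].[Li+].[CH2-]C(=O)[CH-]C1=CC(=O)OC(C)(C)O1 | intermediate
14 | diketo-dioxinone (key-step precursor) | Brc1ccc2c(c1)[C@@H](C(=O)CC(=O)CC1=CC(=O)OC(C)(C)O1)[C@H](c1ccc(OCc3ccccc3)cc1)O2 | intermediate
15 | acylketene R–CO–CH2–CO–CH2–CO–CH=C=O (R = ring A/B unit bonded through C3) | Brc1ccc2c(c1)[C@@H](C(=O)CC(=O)CC(=O)C=C=O)[C@H](c1ccc(OCc3ccccc3)cc1)O2 | intermediate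
16 | methyl 7-[(2R,3R)-2-(4-benzyloxyphenyl)-5-bromo-2,3-dihydrobenzofuran-3-yl]-3,5,7-trioxoheptanoate | Brc1ccc2c(c1)[C@@H](C(=O)CC(=O)CC(=O)CC(=O)OC)[C@H](c1ccc(OCc3ccccc3)cc1)O2 | intermediate
17 | methyl 2-[(2R,3R)-2-(4-benzyloxyphenyl)-5-bromo-2,3-dihydrobenzofuran-3-yl]-4,6-dihydroxybenzoate (key-step product) | Brc1ccc2c(c1)[C@@H](c1cc(O)cc(O)c1C(=O)OC)[C@H](c1ccc(OCc3ccccc3)cc1)O2 | intermediate
18 | methyl 4-(benzyloxy)-2-[(2R,3R)-2-(4-benzyloxyphenyl)-5-bromo-2,3-dihydrobenzofuran-3-yl]-6-hydroxybenzoate | Brc1ccc2c(c1)[C@@H](c1cc(OCc3ccccc3)cc(O)c1C(=O)OC)[C@H](c1ccc(OCc3ccccc3)cc1)O2 | intermediate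
19 | 5-(benzyloxy)-3-[(2R,3R)-2-(4-benzyloxyphenyl)-5-bromo-2,3-dihydrobenzofuran-3-yl]-2-(hydroxymethyl)phenol | Brc1ccc2c(c1)[C@@H](c1cc(OCc3ccccc3)cc(O)c1CO)[C@H](c1ccc(OCc3ccccc3)cc1)O2 | intermediate
20 | 4-(benzyloxy)-2-[(2R,3R)-2-(4-benzyloxyphenyl)-5-bromo-2,3-dihydrobenzofuran-3-yl]-6-hydroxybenzaldehyde | Brc1ccc2c(c1)[C@@H](c1cc(OCc3ccccc3)cc(O)c1C=O)[C@H](c1ccc(OCc3ccccc3)cc1)O2 | intermediate
21 | 1,3-bis(benzyloxy)-5-bromobenzene | Brc1cc(OCc2ccccc2)cc(OCc2ccccc2)c1 | starting material
22 | 3,5-bis(benzyloxy)phenylmagnesium bromide | Br[Mg]c1cc(OCc2ccccc2)cc(OCc2ccccc2)c1 | intermediate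
23 | ortho-hydroxybenzhydrol (C3' carbinol, both epimers) | Brc1ccc2c(c1)[C@@H](c1cc(OCc3ccccc3)cc(O)c1C(O)c1cc(OCc3ccccc3)cc(OCc3ccccc3)c1)[C@H](c1ccc(OCc3ccccc3)cc1)O2 | intermediate
24 | ortho-hydroxybenzhydryl p-tolyl sulfone (both epimers at C3') | Brc1ccc2c(c1)[C@@H](c1cc(OCc3ccccc3)cc(O)c1C(c1cc(OCc3ccccc3)cc(OCc3ccccc3)c1)S(=O)(=O)c1ccc(C)cc1)[C@H](c1ccc(OCc3ccccc3)cc1)O2 | intermediate
25 | 4,7,7-trimethyl-6-thiabicyclo[3.2.1]octane (isothiocineole, one enantiomer; its stereocentres are left unspecified in the SMILES of 25, 26 and 28) | CC1CCC2CC1SC2(C)C | starting material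
26 | S-[4-(benzyloxy)benzyl] sulfonium triflate of 25 | CC1CCC2CC1[S+](Cc1ccc(OCc3ccccc3)cc1)C2(C)C.[O-]S(=O)(=O)C(F)(F)F | intermediate
27 | ortho-quinone methide of ring C (C7a'=O, C3a'=C3'H–ring E) | Brc1ccc2c(c1)[C@@H](C1=CC(OCc3ccccc3)=CC(=O)C1=Cc1cc(OCc3ccccc3)cc(OCc3ccccc3)c1)[C@H](c1ccc(OCc3ccccc3)cc1)O2 | intermediate
28 | sulfonium 4-(benzyloxy)benzylide derived from 26 | CC1CCC2CC1[S+]([CH-]c1ccc(OCc3ccccc3)cc1)C2(C)C | intermediate
29 | pentabenzyl C5 bromide (2R,3R,2'R,3'R) | Brc1ccc2c(c1)[C@@H](c1cc(OCc3ccccc3)cc3c1[C@@H](c1cc(OCc4ccccc4)cc(OCc4ccccc4)c1)[C@H](c1ccc(OCc4ccccc4)cc1)O3)[C@H](c1ccc(OCc3ccccc3)cc1)O2 | intermediate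
30 | C5 aryllithium from 29 | [Li]c1ccc2c(c1)[C@@H](c1cc(OCc3ccccc3)cc3c1[C@@H](c1cc(OCc4ccccc4)cc(OCc4ccccc4)c1)[C@H](c1ccc(OCc4ccccc4)cc1)O3)[C@H](c1ccc(OCc3ccccc3)cc1)O2 | intermediate
31 | pentabenzyl C5 aldehyde (2R,3R,2'R,3'R) | O=Cc1ccc2c(c1)[C@@H](c1cc(OCc3ccccc3)cc3c1[C@@H](c1cc(OCc4ccccc4)cc(OCc4ccccc4)c1)[C@H](c1ccc(OCc4ccccc4)cc1)O3)[C@H](c1ccc(OCc3ccccc3)cc1)O2 | intermediate
32 | CNP0318276.1 (2R,3R,2'R,3'R) | O=Cc1ccc2c(c1)[C@@H](c1cc(O)cc3c1[C@@H](c1cc(O)cc(O)c1)[C@H](c1ccc(O)cc1)O3)[C@H](c1ccc(O)cc1)O2 | target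

**Step count**
Total steps: 17.
Longest linear sequence: 15 (steps 1–5, 7–13, 15–17). Steps 6 and 14 are one-step side branches.

**Steps most likely to fail**

Step 15. The ylide may add only slowly to the crowded C3' terminus, so the quinone methide oligomerises or is recaptured by sulfinate. The facial bias of the reagent may also be opposed by the resident C3 substituent, giving poor facial selectivity. The fallback uses known chemistry and sets out from 23.
- The phenol is alkylated with 3 (K2CO3, DMF) to the aryl 4-(benzyloxy)benzyl ether carbinol F1.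
- Dess–Martin periodinane gives the diaryl ketone F2.
- Hydrazine hydrate with AcOH in hot n-butanol gives the hydrazone F3.
- MnO2 gives the diaryldiazomethane F4.
- Rh2(PTAD)4 (dirhodium tetrakis[(1-adamantyl)(phthalimido)acetate], in the enantiomeric form that leads to 3'R) brings about an enantioselective donor/donor carbene 1,5 C–H insertion into the O–CH2–aryl group. This gives the cis (2'S,3'R) dihydrobenzofuran F5.
- CF3CO2H in CH2Cl2 epimerises C2' by reversible opening of C2'–O1' to the para-quinone methide cation, and the route is rejoined at 29.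

Step 8. Methoxide may cleave the hindered acyl group by retro-Claisen attack. The ketene or triketo ester may lactonise to a 4-hydroxy-2-pyranone. The aldol at the branched C7 ketone may be sluggish, or the trans relation at C3 may erode before ring closure. The fallback sets out from 14 and avoids both the ketene and methanol.
- Et3N in CH2Cl2 at rt lets the dioxinone dienolate carbon (future C3a') add to the same ketone. Aromatisation with the dioxinone ring intact gives the 7-hydroxy-2,2-dimethyl-4H-benzo[d][1,3]dioxin-4-one F6, in which only the C6' hydroxyl is free.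
- BnBr and K2CO3 give the benzyl ether F7.
- LiAlH4 opens and reduces the acetonide lactone, and the route is rejoined at 19.

Step 17. The formyl group may be over-reduced, or the benzylic C2–O1 and C2'–O1' bonds may be opened reductively, before all five benzyl ethers are cleaved. The fallback sets out from 31 and replaces reduction by Lewis-acid debenzylation with a cation scavenger (BCl3, pentamethylbenzene, CH2Cl2, −78 °C). This is known to tolerate aromatic aldehydes, and it reaches 32 directly. It makes no new compound (F0).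

**Further compounds**
F1 | step 15 | aryl 4-(benzyloxy)benzyl ether carbinol (both epimers at C3') | Brc1ccc2c(c1)[C@@H](c1cc(OCc3ccccc3)cc(OCc3ccc(OCc4ccccc4)cc3)c1C(O)c1cc(OCc3ccccc3)cc(OCc3ccccc3)c1)[C@H](c1ccc(OCc3ccccc3)cc1)O2
F2 | step 15 | diaryl ketone | Brc1ccc2c(c1)[C@@H](c1cc(OCc3ccccc3)cc(OCc3ccc(OCc4ccccc4)cc3)c1C(=O)c1cc(OCc3ccccc3)cc(OCc3ccccc3)c1)[C@H](c1ccc(OCc3ccccc3)cc1)O2
F3 | step 15 | hydrazone | Brc1ccc2c(c1)[C@@H](c1cc(OCc3ccccc3)cc(OCc3ccc(OCc4ccccc4)cc3)c1C(=NN)c1cc(OCc3ccccc3)cc(OCc3ccccc3)c1)[C@H](c1ccc(OCc3ccccc3)cc1)O2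
F4 | step 15 | diaryldiazomethane | Brc1ccc2c(c1)[C@@H](c1cc(OCc3ccccc3)cc(OCc3ccc(OCc4ccccc4)cc3)c1C(=[N+]=[N-])c1cc(OCc3ccccc3)cc(OCc3ccccc3)c1)[C@H](c1ccc(OCc3ccccc3)cc1)O2
F5 | step 15 | cis (2'S,3'R) dihydrobenzofuran | Brc1ccc2c(c1)[C@@H](c1cc(OCc3ccccc3)cc3c1[C@@H](c1cc(OCc4ccccc4)cc(OCc4ccccc4)c1)[C@@H](c1ccc(OCc4ccccc4)cc1)O3)[C@H](c1ccc(OCc3ccccc3)cc1)O2
F6 | step 8 | 5-[(2R,3R)-2-(4-benzyloxyphenyl)-5-bromo-2,3-dihydrobenzofuran-3-yl]-7-hydroxy-2,2-dimethyl-4H-benzo[d][1,3]dioxin-4-one | Brc1ccc2c(c1)[C@@H](c1cc(O)cc3OC(C)(C)OC(=O)c13)[C@H](c1ccc(OCc3ccccc3)cc1)O2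
F7 | step 8 | 7-(benzyloxy) ether of F6 | Brc1ccc2c(c1)[C@@H](c1cc(OCc3ccccc3)cc3OC(C)(C)OC(=O)c13)[C@H](c1ccc(OCc3ccccc3)cc1)O2
F0 | step 17 | none | none
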